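**Retrosynthetic overview**
1. Target ⇒ a bicyclic dihydrofuran that carries two PhSO2 groups on C14 and a silyl ether on O17. The forward steps are desilylation, reductive loss of both sulfonyl groups and O-acetylation.
2. Bicycle ⇒ its acyclic isomer, a 2-alkynyl oxirane with a CH(SO2Ph)2 chain end. One zerovalent-palladium isomerisation makes C1–C14 (carbocycle) and O–C2 and breaks O–C15. The oxirane ring (O, C16, C15) takes up C1 and C2 and becomes the 2,5-dihydrofuran (three to five ring atoms).
3. Enabling feature: in the dihydrofuran ring, C15=C1–C2 is an allyl unit. Its middle carbon C1 bears carbocycle carbon C14, its ends C15 and C2 are tied by C16–O, and C15 bears two CH2O arms (C16, C17). A propargylic oxirane gives this pattern when a soft carbanion adds to the middle carbon and its own alkoxide adds to the far end.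
4. Acyclic precursor ⇒ farnesyl acetate (C2–C13), bis(phenylsulfonyl)methane (C14), Me3SiCHN2 (C1) and 2-bromoallyl alcohol (C15–C17). Shi epoxidation sets C7/C8. Sharpless epoxidation sets C15, whose chirality is passed on to C2.
5. Ring order: C7–C8 oxirane (step 3), C15–C16 oxirane (step 9), then carbocycle and dihydrofuran together (step 11).

Key step: step 11

Numbering (cembrane): C1 is the ring sp2 carbon bonded to carbocycle CH2 C14. C2 is the O-bearing CH. C3=C4(Me), the C7–C8(Me) oxirane and C11=C12(Me) follow along the carbocycle. C15 is the other ring sp2 carbon, C16 is the ring OCH2 and C17 is the CH2OAc carbon.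
Assumption: zerovalent palladium ionises the propargylic C–O bond anti, and the alkoxide attacks the η3-allyl anti to the metal, as is usual for these bond types.

Step 1
Reactants: 1 (2E,6E)-farnesyl acetate
Product: 2 (2E,6E,10E)-12-hydroxyfarnesyl acetate
Conditions: SeO2 (cat.), t-BuOOH, salicylic acid (cat.), CH2Cl2, 0 °C to rt
Reagents that add atoms: tert-butyl hydroperoxide CC(C)(C)OO
Why: Selenium dioxide allylic oxidation (ene reaction, then [2,3]-shift) should attack the terminal, most electron-rich olefin and give the (E)-allylic alcohol, because the olefin next to the acetate is deactivated.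

Step 2
Reactants: 2 (2E,6E,10E)-12-hydroxyfarnesyl acetate
Product: 3 (2E,6E,10E)-12-(methoxycarbonyloxy)farnesyl acetate
Conditions: ClCO2Me, pyridine, CH2Cl2, 0 °C
Reagents that add atoms: methyl chloroformate COC(=O)Cl
Why: O-Acylation of the primary allylic alcohol gives a carbonate that ionises faster than the acetate in step 4 and meanwhile deactivates the C11=C12 olefin.

Step 3
Reactants: 3 (2E,6E,10E)-12-(methoxycarbonyloxy)farnesyl acetate
Product: 4 (2E,6S,7S,10E)-6,7-epoxy-12-(methoxycarbonyloxy)farnesyl acetate
Conditions: L-fructose-derived Shi ketone (30 mol %), KHSO5 (as 2KHSO5·KHSO4·K2SO4), K2CO3, Bu4NHSO4 (cat.), Na2B4O7/Na2EDTA buffer, MeCN–CH2(OMe)2–H2O, 0 °C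
Reagents that add atoms: potassium peroxymonosulfate [K+].[O-]S(=O)(=O)OO
Why: In this Shi epoxidation the chiral dioxirane should pick the only olefin without an allylic acyloxy group and, through the spiro transition state, give the trans (7S,8S)-oxirane, since the D-fructose-derived ketone gives R,R-epoxides.

Step 4
Reactants: 4 (2E,6S,7S,10E)-6,7-epoxy-12-(methoxycarbonyloxy)farnesyl acetate; 5 bis(phenylsulfonyl)methane
Product: 6 bis-sulfone acetate (C13–CH(SO2Ph)2 chain end, 7S,8S)
Conditions: Pd2(dba)3·CHCl3 (2.5 mol %), dppe (6 mol %), 5 (excess), THF, rt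
Reagents that add atoms: none
Why: In this Tsuji–Trost allylation under neutral conditions the carbonate ionises in preference to the acetate, its methoxide deprotonates 5, and the soft carbanion attacks the primary allyl terminus C13 with the E olefin retained.

Step 5
Reactants: 6 bis-sulfone acetate
Product: 7 bis-sulfone allylic alcohol
Conditions: K2CO3, MeOH, 0 °C to rt; aq NH4Cl
Reagents that add atoms: none
Why: Base-catalysed transesterification removes the acetate, while the oxirane and the reversibly deprotonated bis-sulfone are untouched.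

Step 6
Reactants: 7 bis-sulfone allylic alcohol
Product: 8 bis-sulfone (E)-enal
Conditions: MnO2, CH2Cl2, rt
Reagents that add atoms: none
Why: MnO2 oxidation is selective for the allylic alcohol and keeps the E geometry of C3=C4.

Step 7
Reactants: 8 bis-sulfone (E)-enal
Product: 9 bis-sulfone terminal (E)-enyne
Conditions: Me3SiCHN2 (2.3 equiv), LiN(iPr)2 (2.2 equiv), THF, −78 °C, then 8, to 0 °C; aq NH4Cl
Reagents that add atoms: (trimethylsilyl)diazomethane C[Si](C)(C)C=[N+]=[N-]
Why: In this Colvin rearrangement the lithiated diazo compound adds to the aldehyde, loss of Me3SiOLi and N2 gives an alkylidene carbene, its 1,2-hydrogen shift forms the alkyne (new carbon C1), and the first equivalent only masks the acidic C14–H as its anion.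

Step 8
Reactants: 9 bis-sulfone terminal (E)-enyne; 10 2-bromoprop-2-en-1-ol
Product: 11 cross-conjugated dienynol (C16H2=C15(C17H2OH)–C1≡C2)
Conditions: PdCl2(PPh3)2 (3 mol %), CuI (5 mol %), iPr2NH, THF, rt to 40 °C
Reagents that add atoms: none
Why: Sonogashira coupling of the terminal alkyne with the vinyl bromide adds C15–C17 in one step, and neither the isolated oxirane nor the bis-sulfone offers the catalyst a reaction site.

Step 9
Reactants: 11 cross-conjugated dienynol
Product: 12 (15S)-alkynyl oxirane alcohol
Conditions: Ti(OiPr)4 (20 mol %), L-(+)-diisopropyl tartrate (24 mol %), t-BuOOH (decane), 4 Å molecular sieves, CH2Cl2, −20 °C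
Reagents that add atoms: tert-butyl hydroperoxide CC(C)(C)OO
Why: Sharpless asymmetric epoxidation touches only the olefin of the allylic alcohol, and L-(+)-tartrate should deliver oxygen in the sense that turns allyl alcohol into (S)-glycidol, which here gives (S)-C15.

Step 10
Reactants: 12 (15S)-alkynyl oxirane alcohol
Product: 13 (15R)-alkynyl oxirane tert-butyldiphenylsilyl ether (same spatial arrangement, changed descriptor)
Conditions: t-BuPh2SiCl, imidazole, CH2Cl2, 0 °C to rt
Reagents that add atoms: tert-butyl(chloro)diphenylsilane CC(C)(C)[Si](Cl)(c1ccccc1)c1ccccc1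
Why: Silylation makes the two CH2O arms on C15 permanently different with a group that neither migrates nor leaves, which an acetate would not guarantee next to an alkoxide.

Step 11
Reactants: 13 (15R)-alkynyl oxirane tert-butyldiphenylsilyl ether
Product: 14 (2S,7S,8S)-bicyclic dihydrofuran 14,14-bis-sulfone silyl ether
Conditions: Pd2(dba)3·CHCl3 (5 mol %), dppe (12 mol %), THF, 55 °C, 13 added by syringe pump over 12 h (final 1 mM)
Reagents that add atoms: none
Why: Proposed new method: zerovalent palladium opens the alkynyl oxirane by anti SN2′ attack at C2 to give an η3-propargyl/allenyl palladium cation and the C16 alkoxide, which takes the single acidic proton of the molecule from C14, and the soft bis-sulfonyl carbanion then adds to the central carbon C1 and closes the 14-membered carbocycle (endo-type closure with C1 and C2 both in the ring, C14 and C3 cis on C1=C2). The palladacyclobutene is protonated at C2 by the C16–OH, the only proton source left, and the regenerated alkoxide attacks C2 of the η3-allyl C15–C1–C2 anti to palladium (5-endo-type allylic etherification), so O–C15 is exchanged for O–C2 and the ring O/C16/C15 grows by C1 and C2 into the 2,5-dihydrofuran with its tetrasubstituted olefin. The closest known reaction types are the palladium-catalysed addition of soft carbon nucleophiles to the central carbon of 2-(1-alkynyl)oxiranes and propargylic carbonates with capture of the resulting η3-allyl by an oxygen nucleophile, double cyclisations on such allyl dication equivalents, and neutral macrocyclisation of bis-sulfones onto epoxide-derived palladium cations. The new stereocentre C2 is set by chirality transfer from C15: anti ionisation, retention of the Pd–C15 relation in the palladacycle and anti C–O closure turn (15R)-13 into (2S)-14, and syn/anti exchange of the allyl does not erode this because only forms with C16 anti can close and both of them carry the metal on the same face of C2. Re-closure to an oxirane (3-exo at C15) is reversible under the catalyst, attack at C4 would need a seven-membered ring and a tertiary ether, and the dihydrofuran does not re-ionise, so it is the sink. The C7–C8 oxirane has no π neighbour and is inert, the silyl ether keeps O17 out of the reaction, the quaternary C14 leaves no second carbanion to compete with the alkoxide, and high dilution with a small-bite-angle diphosphine favours the cationic η3 form and ring closure over oligomers.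

Step 12
Reactants: 14 (2S,7S,8S)-bicyclic dihydrofuran 14,14-bis-sulfone silyl ether
Product: 15 bicyclic bis-sulfone C17 alcohol
Conditions: Bu4NF, THF, 0 °C
Reagents that add atoms: none
Why: Fluoride desilylation frees O17 before the reduction, so that the allylic C17–O group is a hydroxyl or alkoxide and hence a very poor leaving group.

Step 13
Reactants: 15 bicyclic bis-sulfone C17 alcohol
Product: 17 (2S,7S,8S)-17-hydroxy bicycle (deacetyl target), via monosulfone alcohol 16 (not isolated)
Conditions: Mg turnings (excess), MeOH–THF, 0 °C to rt; aq NH4Cl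
Reagents that add atoms: none
Why: Reductive desulfonylation by electron transfer removes both sulfonyl groups in turn, protonation at the less hindered terminus C14 should keep the tetrasubstituted C1=C15 olefin, and the ring C16–O bond lies in the nodal plane of the allyl system so it is not aligned for elimination.

Step 14
Reactants: 17 (2S,7S,8S)-17-hydroxy bicycle (deacetyl target)
Product: 18 target CNP0140293.1
Conditions: Ac2O, pyridine, DMAP (cat.), CH2Cl2, 0 °C
Reagents that add atoms: acetic anhydride CC(=O)OC(C)=O
Why: Acetylation of the only hydroxyl group under mild basic conditions leaves the oxirane, the olefins and C2 untouched.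

**Compound list**
1 | (2E,6E)-farnesyl acetate | CC(C)=CCC/C(C)=C/CC/C(C)=C/COC(C)=O | starting material
2 | (2E,6E,10E)-12-hydroxyfarnesyl acetate | OC/C(C)=C/CC/C(C)=C/CC/C(C)=C/COC(C)=O | intermediate
3 | (2E,6E,10E)-12-(methoxycarbonyloxy)farnesyl acetate | COC(=O)OC/C(C)=C/CC/C(C)=C/CC/C(C)=C/COC(C)=O | intermediate
4 | (2E,6S,7S,10E)-6,7-epoxy-12-(methoxycarbonyloxy)farnesyl acetate | COC(=O)OC/C(C)=C/CC[C@]1(C)O[C@H]1CC/C(C)=C/COC(C)=O | intermediate
5 | bis(phenylsulfonyl)methane | O=S(=O)(CS(=O)(=O)c1ccccc1)c1ccccc1 | starting material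
6 | (2E,6S,7S,10E)-6,7-epoxy-3,7,11-trimethyl-13,13-bis(phenylsulfonyl)trideca-2,10-dien-1-yl acetate | O=S(=O)(c1ccccc1)C(C/C(C)=C/CC[C@]1(C)O[C@H]1CC/C(C)=C/COC(C)=O)S(=O)(=O)c1ccccc1 | intermediate
7 | corresponding allylic alcohol | O=S(=O)(c1ccccc1)C(C/C(C)=C/CC[C@]1(C)O[C@H]1CC/C(C)=C/CO)S(=O)(=O)c1ccccc1 | intermediate
8 | corresponding (E)-enal | O=S(=O)(c1ccccc1)C(C/C(C)=C/CC[C@]1(C)O[C@H]1CC/C(C)=C/C=O)S(=O)(=O)c1ccccc1 | intermediate
9 | (3E,7S,8S,11E)-7,8-epoxy-4,8,12-trimethyl-14,14-bis(phenylsulfonyl)tetradeca-3,11-dien-1-yne | O=S(=O)(c1ccccc1)C(C/C(C)=C/CC[C@]1(C)O[C@H]1CC/C(C)=C/C#C)S(=O)(=O)c1ccccc1 | intermediate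
10 | 2-bromoprop-2-en-1-ol | OCC(Br)=C | starting material
11 | 2-methylidene dienynol from 9 and 10 | O=S(=O)(c1ccccc1)C(C/C(C)=C/CC[C@]1(C)O[C@H]1CC/C(C)=C/C#CC(=C)CO)S(=O)(=O)c1ccccc1 | intermediate
12 | (15S)-alkynyl oxirane alcohol | O=S(=O)(c1ccccc1)C(C/C(C)=C/CC[C@]1(C)O[C@H]1CC/C(C)=C/C#C[C@]1(CO)CO1)S(=O)(=O)c1ccccc1 | intermediate
13 | (15R)-alkynyl oxirane tert-butyldiphenylsilyl ether | O=S(=O)(c1ccccc1)C(C/C(C)=C/CC[C@]1(C)O[C@H]1CC/C(C)=C/C#C[C@]1(CO[Si](c2ccccc2)(c2ccccc2)C(C)(C)C)CO1)S(=O)(=O)c1ccccc1 | intermediate
14 | (2S,7S,8S)-bicyclic dihydrofuran 14,14-bis-sulfone silyl ether | CC(C)(C)[Si](OCC1=C2C(S(=O)(=O)c3ccccc3)(S(=O)(=O)c3ccccc3)C/C(C)=C/CC[C@]3(C)O[C@H]3CC/C(C)=C/[C@@H]2OC1)(c1ccccc1)c1ccccc1 | intermediate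
15 | bicyclic bis-sulfone C17 alcohol | OCC1=C2C(S(=O)(=O)c3ccccc3)(S(=O)(=O)c3ccccc3)C/C(C)=C/CC[C@]3(C)O[C@H]3CC/C(C)=C/[C@@H]2OC1 | intermediate
16 | monosulfone alcohol (C14 epimers) | OCC1=C2C(S(=O)(=O)c3ccccc3)C/C(C)=C/CC[C@]3(C)O[C@H]3CC/C(C)=C/[C@@H]2OC1 | intermediate
17 | (2S,7S,8S)-17-hydroxy bicycle (deacetyl target) | OCC1=C2CC/C(C)=C/CC[C@]3(C)O[C@H]3CC/C(C)=C/[C@@H]2OC1 | intermediate
18 | CNP0140293.1, (2S,7S,8S) | CC(=O)OCC1=C2CC/C(C)=C/CC[C@]3(C)O[C@H]3CC/C(C)=C/[C@@H]2OC1 | target

Total step count: 14. Longest linear sequence: 14 steps (1 to 18).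

**Steps most likely to fail**

Step 11. The bulky tertiary carbanion may be too slow at the hindered central carbon. Oligomerisation, attack at an allenyl terminus, or hydride shift of the palladium alkoxide to a carbonyl compound could then take over. Leakage of chirality by exchange between palladium centres is also possible.
- The fallback sets out from 9 and comes back at 14. It separates the ring closure from the ring expansion.
- The dianion of 9 (LiN(SiMe3)2) is acylated with N-methoxy-N-methyl-2-(tert-butyldiphenylsilyloxy)acetamide to the ynone F1.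
- A phosphine-catalysed α-umpolung addition of the bis-sulfone C–H to the α-carbon C1 of the ynone (PBu3 or dppp, AcOH/NaOAc, toluene, high dilution) closes the carbocycle to the (1Z)-dienone F2.
- Wittig methylenation gives the triene silyl ether F3, and Bu4NF gives the trienol F4.
- Sharpless epoxidation with L-(+)-diisopropyl tartrate gives the (15S)-dienyl oxirane alcohol F5, and silylation gives the (15R)-dienyl oxirane silyl ether F6.
- The known Cu(hfacac)2-catalysed ring expansion of vinyl oxiranes to 2,5-dihydrofurans (toluene, heat) then moves oxygen from C15 to C2. If the shift is suprafacial, as assumed here, this gives 14.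

Step 13. The allyl radical/anion stage of the second desulfonylation may shift the C1=C15 double bond or expel an allylic oxygen, and magnesium methoxide may open the oxirane.
- The fallback sets out from 15 and comes back at 17. It replaces the anionic second stage by an η3-allyl/hydride pathway.
- SmI2 in THF–MeOH at −78 °C removes only the first sulfonyl group through a sulfonyl-stabilised carbanion, and 16 is isolated.
- Pd(PPh3)4 with NaBH4 in THF–iPrOH then ionises the allylic sulfone and delivers hydride to the less hindered terminus C14.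

Step 9. The electron-poor 1,1-disubstituted enyne olefin may be epoxidised slowly and with insufficient facial selectivity, and the titanium alkoxides may open the product.
- The fallback sets out from 11 and comes back at 15. It moves stereocontrol from the substrate to the catalyst.
- VO(acac)2/t-BuOOH gives the C15-epimeric oxirane alcohol F7, which is cyclised unprotected under the conditions of step 11. The ligand is one enantiomer of N,N′-(cyclohexane-1,2-diyl)bis[2-(diphenylphosphino)benzamide] in place of dppe.
- After ionisation C15 bears two equivalent CH2O arms, so its configuration is erased. Either arm can close, and the chiral ligand decides the face of C2. The matching ligand enantiomer is found in one pair of experiments.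

**Further compounds**
F1 | step 11 | acyclic ynone silyl ether | O=S(=O)(c1ccccc1)C(C/C(C)=C/CC[C@]1(C)O[C@H]1CC/C(C)=C/C#CC(=O)CO[Si](c1ccccc1)(c1ccccc1)C(C)(C)C)S(=O)(=O)c1ccccc1
F2 | step 11 | macrocyclic (1Z,3E)-dienone | O=S(=O)(c1ccccc1)C1(S(=O)(=O)c2ccccc2)C/C(C)=C/CC[C@]2(C)O[C@H]2CC/C(C)=C/C=C1/C(=O)CO[Si](c1ccccc1)(c1ccccc1)C(C)(C)C
F3 | step 11 | macrocyclic triene silyl ether | O=S(=O)(c1ccccc1)C1(S(=O)(=O)c2ccccc2)C/C(C)=C/CC[C@]2(C)O[C@H]2CC/C(C)=C/C=C1/C(=C)CO[Si](c1ccccc1)(c1ccccc1)C(C)(C)C
F4 | step 11 | macrocyclic trienol | O=S(=O)(c1ccccc1)C1(S(=O)(=O)c2ccccc2)C/C(C)=C/CC[C@]2(C)O[C@H]2CC/C(C)=C/C=C1/C(=C)CO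
F5 | step 11 | (15S)-macrocyclic dienyl oxirane alcohol | O=S(=O)(c1ccccc1)C1(S(=O)(=O)c2ccccc2)C/C(C)=C/CC[C@]2(C)O[C@H]2CC/C(C)=C/C=C1/[C@]2(CO)CO2
F6 | step 11 | (15R)-macrocyclic dienyl oxirane silyl ether | O=S(=O)(c1ccccc1)C1(S(=O)(=O)c2ccccc2)C/C(C)=C/CC[C@]2(C)O[C@H]2CC/C(C)=C/C=C1/[C@]2(CO[Si](c3ccccc3)(c3ccccc3)C(C)(C)C)CO2
F0 | step 13 | none | none
F7 | step 9 | C15-epimeric alkynyl oxirane alcohol | O=S(=O)(c1ccccc1)C(C/C(C)=C/CC[C@]1(C)O[C@H]1CC/C(C)=C/C#CC1(CO)CO1)S(=O)(=O)c1ccccc1
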